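Compound numbers are fixed first and used throughout: 1–10 build the aldehyde fragment, 11–17 the allylboronate, 18–25 cover the annulation and the end game (25 is the target). Rings: A = the guaiacyl ring on the benzyl carbon, B = the tetrahydrofuran (O1, C2 aryl-bearing, C3 with CH2OH, C4 carbinol, C5 methylene), C = the benzo ring of the benzofuran, D = the dihydrofuran ring, E = the guaiacyl ring at benzofuran C2.

## The problem

Compound 25 joins two lignan motifs through the tetrasubstituted benzene ring C: a 2-aryl-3-hydroxymethyl-4-benzyl-4-hydroxytetrahydrofuran (ring B) sits at C5 of a 2-aryl-3-hydroxymethyl-7-methoxy-2,3-dihydrobenzofuran (rings C/D). There are five stereocentres in two clusters. In ring B, the aryl group at C2, the CH2OH at C3 and the benzyl group at C4 lie on one face and the tertiary hydroxyl on the other; in ring D, C2 and C3 are cis. The flat ring C separates the clusters, so neither can steer the other and each has to be set in absolute terms by a catalyst or reagent. Inside ring B, C2 and C3 can be set together in one cyclic transition state and can then control C4 by blocking a face. The cis-dihydrobenzofuran is the less stable isomer: it epimerises at C3 while C3 carries a carbonyl group, and its benzylic aryl ether, like the benzylic C2–O1 bond of ring B, can ionise under acid because both aryl groups are para-oxygenated. The same benzylic C–O bonds limit how forcing a final hydrogenolysis may be, and the phenols and the tertiary alcohol are best unmasked late. The enabling feature is in ring B: O1 and C2 with its aryl group are an aryl aldehyde in disguise, and C3–C4–C5 is a 2-substituted allyl unit once C4 is read as an exocyclic methylene carbon, from which the benzyl carbinol can be made afterwards.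

## Retrosynthesis

**Protecting groups (25 ← 24 ← 23).** The last two operations only cleave O–Si and O–benzyl bonds. Phenols are carried as benzyl ethers and primary alcohols as TBS ethers. Aryl benzyl ethers hydrogenolyse quickly under mild conditions, which spares the two cyclic benzylic ethers; alkyl benzyl ethers would need longer exposure, and phenolic silyl ethers would be at risk under the alkoxide base of the annulation. The forward steps need only neutral fluoride and neutral hydrogenation.

**The C4 carbinol (23 ← 20 + 22, 20 ← 19).** The bond between ring A and its benzylic CH2 is cut, together with the C4–O bond of an epoxide, giving spiro-epoxide 20 and aryl Grignard reagent 22 (from bromide 21). Epoxide 20 goes back to the exocyclic alkene 19. The neighbouring cut, a benzyl metal adding to a C4 ketone, would bring carbon in from the open face and give the C4 epimer. The epoxide route uses the same facial bias correctly: oxygen arrives on the open face and the aryl nucleophile touches only the CH2. The precursor 19 has one stereocentre and one aryl ring fewer. The forward reactions must epoxidise anti to the C3 substituent and open the epoxide at CH2 without Lewis-acid rearrangement.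

**Ring B (19 ← 10 + 17).** C2–C3 and O1–C5 are cut, giving aldehyde 10 and the bifunctional allylboronate 17. A stepwise aldol-then-alkylation approach would need separate operations for C4 and C5, and a trimethylenemethane cycloaddition could not place the C3 substituent with control. This cut halves the molecule and builds one ring, two bonds and two stereocentres in a single flask. It asks for syn selectivity from the boronate geometry (CH2OTBS cis to CH2B), for catalyst control of the aldehyde face, and for ring closure that is faster than silyl migration.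

**The boronate (17 ← 16 ← 15 ← 14 ← 13 ← 11 + 12).** Chloride 17 comes from alcohol 16 and ester 15 by functional-group change; 15 comes from an SN2' borylation of acetate 14, and 14 from the Morita–Baylis–Hillman adduct 13 of silyloxyacetaldehyde 11 and methyl acrylate 12. Borylating a precursor that already holds the chloride is rejected, because the boryl-copper species would expel chloride in preference to acetate. All four carbons and the alkene geometry come from two commodity chemicals. The sequence must deliver the isomer with CH2OTBS cis to CH2B, and the allylboronate must survive hydride reduction and chlorination.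

**The aldehyde (10 ← 9 ← 7 ← 6 ← 5 ← 4 ← 3 ← 1 + 2).** Silyl ether 10 and hydroxy aldehyde 9 lead back to cis ester 7, with the aldehyde masked as a dimethyl acetal. The stereo-defining cut is C2–C3 of ring D: a dirhodium carbenoid from diazo ester 6 inserts into the benzylic O–CH2 bond. This cut gives the cis isomer kinetically and sets both centres at once; the three other ring-D closures are weighed in the next section. Diazo transfer (6 ← 5), Negishi coupling of a Reformatsky reagent with the aryl iodide (5 ← 4), acetal formation (4 ← 3) and Mitsunobu etherification (3 ← 1 + 2) reduce everything to 5-iodovanillin 1 and the commercial benzyl alcohol 2. The insertion must be cis- and enantioselective, and everything after it must avoid base while C3 carries an ester and strong acid throughout.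

## Roads not taken

**Alternative 1:** The cut is C2–C3 of ring D, but made at the very end. The aryl diazoacetate A1, carrying the complete silylated tetrahydrofuran, would lose nitrogen with Rh2(S-PTTL)4 and insert into the ortho ArCH2O–H bond to give the cis ester A2.
- Merits: it uses the same proven insertion, the fragile cis ring has to survive only an ester reduction and one fluoride deprotection, and all-silyl protection allows a single unmasking step.
- Weak points: ring B with its three stereocentres must be built first, on an arene that already carries the latent acetate arm, so the acidic arylacetate or an aryl iodide would have to pass through an alkoxide cyclisation and an aryl Grignard step. The least forgiving reaction would then be run on the most valuable, most functionalised material, and the route is linear.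
- Comparison: Alternative 1 is better at shielding the cis-benzofuran and at final deprotection. The chosen plan answers this by removing the C3 carbonyl immediately after the insertion, after which no step uses strong acid or enolising base, and by running the carbenoid step early on a simple substrate close to precedent, in a convergent route.

**Alternative 2:** The cut is C3–C3a. Bromine–lithium exchange on the threo bromoaryl ether epoxide A3 would give an aryllithium that attacks the inner epoxide carbon with inversion (5-exo), giving the cis hydroxymethyl acetal A4, which is the same compound as 8.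
- Merits: the absolute configuration would come from Sharpless-type epoxidation chemistry, no diazo compound or rhodium is needed, and the route would merge with the present one at 8.
- Weak points: A3 needs a secondary aryl ether at a 4-alkoxybenzylic carbon made with full stereochemical fidelity, where ionisation threatens any displacement. The exo attack must hit the more hindered epoxide carbon against the 6-endo path to a chromanol. The benzylic α-aryloxy hydrogen invites Wittig rearrangement or elimination under the lithiation conditions.
- Comparison: step count is about equal and the source of chirality is arguably more dependable than a carbenoid catalyst on a new substrate. The relative configuration, however, rests on a contested ring opening, whereas the insertion gives cis directly.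

**Alternative 3:** The cut is O1–C7a. The secondary benzylic alcohol of A5 would couple with the ortho bromide (CuI, 3,4,7,8-tetramethyl-1,10-phenanthroline, Cs2CO3) with retention to give dihydrobenzofuran A6.
- Merits: no bond to a stereocentre is broken, so the cis relationship is as secure as the aldol chemistry that would set the two centres of A5, and the metal is cheap.
- Weak points: the bromide is flanked by methoxy and a branched alkyl group, and the alkoxide must survive hot carbonate without oxidation or elimination at copper. A6 lacks the C5 carbon, so a later formylation must choose C5 over C4 and C6 and leave ring E alone, and the tosylate must be exchanged before the end game.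
- Comparison: Alternative 3 is at least as reliable for the relative configuration, but it costs several extra steps and adds a regiochemical question that the chosen plan avoids by carrying the C5 carbon from 5-iodovanillin.

Key step: step 13

Assumption (chemistry): 2, 11 and 21 are taken as purchasable, and the sense of induction of Rh2(S-PTTL)4 (step 5) and of (R)-TRIP (step 13) is assigned by analogy with the parent substrates; the mirror-image catalyst would be used if a correlation shows the opposite sense.

## Route

Step 1
Reactants: 1 5-iodovanillin (4-hydroxy-3-iodo-5-methoxybenzaldehyde); 2 [4-(benzyloxy)-3-methoxyphenyl]methanol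
Product: 3 4-{[4-(benzyloxy)-3-methoxyphenyl]methoxy}-3-iodo-5-methoxybenzaldehyde
Conditions: PPh3, DIAD, THF, 0 °C to rt
Reagents that add atoms: none
Why: Mitsunobu etherification; the phenol of 1 is acidified by the para formyl and ortho iodo groups and the primary benzylic alcohol is activated as its oxyphosphonium salt, so no halide has to be made first.

Step 2
Reactants: 3 the aldehyde from step 1
Product: 4 2-{[4-(benzyloxy)-3-methoxyphenyl]methoxy}-5-(dimethoxymethyl)-1-iodo-3-methoxybenzene
Conditions: HC(OMe)3, MeOH, PPTS (cat.), rt; Et3N quench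
Reagents that add atoms: trimethyl orthoformate, COC(OC)OC; methanol, CO
Why: Acid-catalysed acetalisation with the orthoformate as water scavenger; the acetal hides the aldehyde from the zinc enolate, the amidine base and the carbenoid, and PPTS is too weak to cleave the alkoxybenzyl aryl ether.

Step 3
Reactants: 4 the iodo acetal
Product: 5 methyl 2-[2-{[4-(benzyloxy)-3-methoxyphenyl]methoxy}-5-(dimethoxymethyl)-3-methoxyphenyl]acetate
Conditions: BrZnCH2CO2Me (from BrCH2CO2Me, Zn, THF), Pd2(dba)3 (2.5 mol%), XPhos (10 mol%), THF, 60 °C
Reagents that add atoms: bromo(2-methoxy-2-oxoethyl)zinc, COC(=O)C[Zn]Br (made from methyl bromoacetate, COC(=O)CBr)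
Why: Negishi-type α-arylation with a Reformatsky reagent; the neutral zinc enolate couples with ortho-alkoxy aryl iodides without strong base and leaves the acetal and both ethers alone.

Step 4
Reactants: 5 the arylacetate
Product: 6 methyl 2-diazo-2-[2-{[4-(benzyloxy)-3-methoxyphenyl]methoxy}-5-(dimethoxymethyl)-3-methoxyphenyl]acetate
Conditions: p-ABSA, DBU, MeCN, 0 °C to rt
Reagents that add atoms: 4-acetamidobenzenesulfonyl azide, CC(=O)Nc1ccc(cc1)S(=O)(=O)N=[N+]=[N-]
Why: Regitz diazo transfer to an arylacetate, the standard entry to donor/acceptor diazo esters; nothing else in 5 is acidic enough to react.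

Step 5
Reactants: 6 the diazo ester
Product: 7 methyl (2R,3S)-2-[4-(benzyloxy)-3-methoxyphenyl]-5-(dimethoxymethyl)-7-methoxy-2,3-dihydro-1-benzofuran-3-carboxylate (2,3-cis)
Conditions: Rh2(S-PTTL)4 (1 mol%), toluene, −60 °C
Reagents that add atoms: none
Why: Intramolecular 1,5 C–H insertion of a dirhodium donor/acceptor carbenoid into the O–CH2 bond, which is activated by the ether oxygen and the electron-rich aryl group, forms C2–C3 of ring D. The chiral carboxylate pocket of dirhodium tetrakis[N-phthaloyl-(S)-tert-leucinate] should set both centres in the concerted insertion and give the kinetic cis ester, as it does for simpler 2-benzyloxyphenyl diazoacetates.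

Step 6
Reactants: 7 the cis ester
Product: 9 (2R,3R)-2-[4-(benzyloxy)-3-methoxyphenyl]-3-(hydroxymethyl)-7-methoxy-2,3-dihydro-1-benzofuran-5-carbaldehyde, via hydroxy acetal 8 (not isolated)
Conditions: i-Bu2AlH, CH2Cl2, −78 °C; then 1 M HCl, THF, 0 °C to rt
Reagents that add atoms: water, O
Why: Non-basic hydride reduction takes the ester to the primary alcohol without enolising C3, after which the cis centre is no longer epimerisable. The dilute acid of the work-up hydrolyses the electron-rich benzaldehyde dimethyl acetal and is too mild to ionise the benzylic aryl ether.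

Step 7
Reactants: 9 the hydroxy aldehyde
Product: 10 (2R,3R)-2-[4-(benzyloxy)-3-methoxyphenyl]-3-{[(tert-butyldimethylsilyl)oxy]methyl}-7-methoxy-2,3-dihydro-1-benzofuran-5-carbaldehyde
Conditions: TBSCl, imidazole, DMF, rt
Reagents that add atoms: tert-butyldimethylsilyl chloride, CC(C)(C)[Si](C)(C)Cl
Why: Standard silylation of a primary alcohol; the aldehyde is inert and the silyl ether removes the hydroxyl that would otherwise bind boron in step 13.

Step 8
Reactants: 11 (tert-butyldimethylsilyloxy)acetaldehyde; 12 methyl acrylate
Product: 13 methyl 4-[(tert-butyldimethylsilyl)oxy]-3-hydroxy-2-methylidenebutanoate (racemic)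
Conditions: DABCO (0.5 equiv), excess 12, MeOH, rt
Reagents that add atoms: none
Why: Morita–Baylis–Hillman reaction of a reactive α-alkoxy aldehyde; the stereocentre is of no consequence because it becomes an sp2 carbon in step 10.

Step 9
Reactants: 13 the Morita–Baylis–Hillman adduct
Product: 14 methyl 3-acetoxy-4-[(tert-butyldimethylsilyl)oxy]-2-methylidenebutanoate (racemic)
Conditions: Ac2O, pyridine, DMAP (cat.), CH2Cl2, 0 °C
Reagents that add atoms: acetic anhydride, CC(=O)OC(C)=O
Why: Acetylation turns the allylic hydroxyl into the leaving group for the SN2' borylation; low temperature avoids acetate transposition.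

Step 10
Reactants: 14 the allylic acetate
Product: 15 methyl (2E)-4-[(tert-butyldimethylsilyl)oxy]-2-[(4,4,5,5-tetramethyl-1,3,2-dioxaborolan-2-yl)methyl]but-2-enoate (CH2OTBS cis to CH2B)
Conditions: B2pin2, CuCl (10 mol%), LiCl, KOAc, DMF, rt
Reagents that add atoms: bis(pinacolato)diboron, CC1(C)OB(OC1(C)C)B1OC(C)(C)C(C)(C)O1
Why: Copper-catalysed allylic borylation of the Hosomi–Miyaura type: the boryl-copper species adds to the acrylate terminus and acetate leaves from the ester enolate (net SN2'). A(1,3) strain in that enolate should place hydrogen, not CH2OTBS, next to the ester, which gives the isomer with CH2OTBS cis to CH2B; the geometry is to be confirmed by NOE before use.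

Step 11
Reactants: 15 the boryl enoate
Product: 16 (2E)-4-[(tert-butyldimethylsilyl)oxy]-2-[(4,4,5,5-tetramethyl-1,3,2-dioxaborolan-2-yl)methyl]but-2-en-1-ol
Conditions: i-Bu2AlH (2.2 equiv), CH2Cl2, −78 °C; aq. potassium sodium tartrate
Reagents that add atoms: none
Why: 1,2-Reduction of an enoate to the allylic alcohol; pinacol boronates tolerate aluminium hydride at low temperature and a neutral tartrate work-up, and the alkene geometry is untouched.

Step 12
Reactants: 16 the allylic alcohol
Product: 17 tert-butyl({(2E)-4-chloro-3-[(4,4,5,5-tetramethyl-1,3,2-dioxaborolan-2-yl)methyl]but-2-en-1-yl}oxy)dimethylsilane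
Conditions: PPh3, CCl4, CH2Cl2, 0 °C to rt
Reagents that add atoms: carbon tetrachloride, ClC(Cl)(Cl)Cl
Why: Appel chlorination under neutral conditions; chloride displaces the oxyphosphonium group at the primary carbon (SN2), so the double bond neither moves nor isomerises and no acid reaches the boronate or the silyl ether.

Step 13
Reactants: 10 the benzofuran aldehyde; 17 the chloromethyl allylboronate
Product: 19 (2R,3R)-2-[4-(benzyloxy)-3-methoxyphenyl]-3-{[(tert-butyldimethylsilyl)oxy]methyl}-5-[(2R,3R)-3-{[(tert-butyldimethylsilyl)oxy]methyl}-4-methylideneoxolan-2-yl]-7-methoxy-2,3-dihydro-1-benzofuran (oxolane 2,3-cis), via homoallylic pinacol borate 18 (not isolated)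
Conditions: (R)-TRIP (10 mol%), 4 Å MS, toluene, −30 to 0 °C; then KOt-Bu, THF, 0 °C to rt
Reagents that add atoms: none
Why: The phosphoric acid hydrogen-bonds to a boronate oxygen and to the formyl hydrogen, and the allyl unit is transferred with allylic transposition through a closed six-membered chair (Zimmerman–Traxler) transition state, forming C2–C3; the closest known reactions are the chiral phosphoric acid-catalysed allyl- and crotylborations of aryl aldehydes with pinacol boronates and the 2-(halomethyl)allyl-metal annulations that give 3-methylenetetrahydrofurans. Because CH2OTBS is cis to CH2B it is axial in the chair while the aryl group of 10 is equatorial, so the syn adduct 18 results and maps onto the 2,3-cis ring: C3 is set relative to C2 by the alkene geometry of 17. The absolute configuration at C2 is set by the catalyst, (R)-TRIP [(R)-3,3'-bis(2,4,6-triisopropylphenyl)-1,1'-binaphthyl-2,2'-diyl hydrogen phosphate] being expected to direct attack on the Re face as with the parent boronates and so give the (R)-carbinol. The benzofuran stereocentres are too far away to interfere, so only catalyst control is needed, and any minor adduct is a diastereomer that can be removed. KOt-Bu then turns borate 18 into the potassium alkoxide, which displaces the allylic chloride in a 5-exo-tet Williamson closure (O1–C5) that touches neither new stereocentre. The closure has to outrun 1,4-silyl migration from the neighbouring CH2OTBS group; the allylic chloride and the five-membered transition state make it fast, and the chloride has no β-hydrogen and cannot eliminate.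

Step 14
Reactants: 19 the methylene tetrahydrofuran
Product: 20 (3R,6R,7R)-6-{(2R,3R)-2-[4-(benzyloxy)-3-methoxyphenyl]-3-{[(tert-butyldimethylsilyl)oxy]methyl}-7-methoxy-2,3-dihydro-1-benzofuran-5-yl}-7-{[(tert-butyldimethylsilyl)oxy]methyl}-1,5-dioxaspiro[2.4]heptane (epoxide oxygen trans to the aryl and CH2OTBS groups)
Conditions: mCPBA, NaHCO3, CH2Cl2, 0 °C
Reagents that add atoms: 3-chloroperoxybenzoic acid, OOC(=O)c1cccc(Cl)c1
Why: Prilezhaev epoxidation of a 1,1-disubstituted alkene; the allylic CH2OTBS at C3 and the cis aryl group at C2 cover one face, so oxygen should be delivered to the other, which fixes C4. The bicarbonate buffer protects the acid-sensitive spiro-epoxide and benzylic ethers.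

Step 15
Reactants: 20 the spiro-epoxide; 21 1-(benzyloxy)-4-bromo-2-methoxybenzene
Product: 23 (3S,4R,5R)-3-{[4-(benzyloxy)-3-methoxyphenyl]methyl}-5-{(2R,3R)-2-[4-(benzyloxy)-3-methoxyphenyl]-3-{[(tert-butyldimethylsilyl)oxy]methyl}-7-methoxy-2,3-dihydro-1-benzofuran-5-yl}-4-{[(tert-butyldimethylsilyl)oxy]methyl}oxolan-3-ol, via aryl Grignard reagent 22 (not isolated)
Conditions: 21, Mg, THF, rt; then CuI (10 mol%), 20, THF, −30 to 0 °C; aq. NH4Cl
Reagents that add atoms: none
Why: Copper-catalysed opening of an epoxide by an aryl Grignard reagent at the unsubstituted carbon (SN2); the C4–O bond is not broken, so C4 keeps the configuration set in step 14 and the new benzyl group ends up cis to the C2 and C3 substituents.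

Step 16
Reactants: 23 the bis-silyl ether
Product: 24 (3S,4R,5R)-3-{[4-(benzyloxy)-3-methoxyphenyl]methyl}-5-{(2R,3R)-2-[4-(benzyloxy)-3-methoxyphenyl]-3-(hydroxymethyl)-7-methoxy-2,3-dihydro-1-benzofuran-5-yl}-4-(hydroxymethyl)oxolan-3-ol
Conditions: TBAF, THF, rt
Reagents that add atoms: none
Why: Fluoride cleavage of two primary TBS ethers under essentially neutral conditions; benzyl ethers, the tertiary alcohol and both benzylic ring ethers are inert.

Step 17
Reactants: 24 the bis-benzyl ether
Product: 25 (3S,4R,5R)-3-[(4-hydroxy-3-methoxyphenyl)methyl]-5-[(2R,3R)-2-(4-hydroxy-3-methoxyphenyl)-3-(hydroxymethyl)-7-methoxy-2,3-dihydro-1-benzofuran-5-yl]-4-(hydroxymethyl)oxolan-3-ol (CNP0284796.1)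
Conditions: H2 (1 atm), 10% Pd/C, EtOAc–MeOH, rt
Reagents that add atoms: none
Why: Hydrogenolysis of aryl benzyl ethers, which are cleaved much faster than the secondary benzylic C–O bonds of rings B and D at ambient pressure in neutral solvent; no stereocentre is involved.

## Compound list

1 | 5-iodovanillin | COc1cc(C=O)cc(I)c1O | starting material
2 | [4-(benzyloxy)-3-methoxyphenyl]methanol | COc1cc(CO)ccc1OCc1ccccc1 | starting material
3 | 4-{[4-(benzyloxy)-3-methoxyphenyl]methoxy}-3-iodo-5-methoxybenzaldehyde | COc1cc(C=O)cc(I)c1OCc1ccc(OCc2ccccc2)c(OC)c1 | intermediate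
4 | 2-{[4-(benzyloxy)-3-methoxyphenyl]methoxy}-5-(dimethoxymethyl)-1-iodo-3-methoxybenzene | COc1cc(C(OC)OC)cc(I)c1OCc1ccc(OCc2ccccc2)c(OC)c1 | intermediate
5 | methyl 2-[2-{[4-(benzyloxy)-3-methoxyphenyl]methoxy}-5-(dimethoxymethyl)-3-methoxyphenyl]acetate | COC(=O)Cc1cc(C(OC)OC)cc(OC)c1OCc1ccc(OCc2ccccc2)c(OC)c1 | intermediate
6 | methyl 2-diazo-2-[2-{[4-(benzyloxy)-3-methoxyphenyl]methoxy}-5-(dimethoxymethyl)-3-methoxyphenyl]acetate | COC(=O)C(=[N+]=[N-])c1cc(C(OC)OC)cc(OC)c1OCc1ccc(OCc2ccccc2)c(OC)c1 | intermediate
7 | methyl (2R,3S)-2-[4-(benzyloxy)-3-methoxyphenyl]-5-(dimethoxymethyl)-7-methoxy-2,3-dihydro-1-benzofuran-3-carboxylate (cis) | COC(OC)c3cc(OC)c4c(c3)[C@H](C(=O)OC)[C@H](c5ccc(OCc6ccccc6)c(OC)c5)O4 | intermediate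
8 | [(2R,3R)-2-[4-(benzyloxy)-3-methoxyphenyl]-5-(dimethoxymethyl)-7-methoxy-2,3-dihydro-1-benzofuran-3-yl]methanol (cis) | COC(OC)c3cc(OC)c4c(c3)[C@H](CO)[C@H](c5ccc(OCc6ccccc6)c(OC)c5)O4 | intermediate (not isolated)
9 | (2R,3R)-2-[4-(benzyloxy)-3-methoxyphenyl]-3-(hydroxymethyl)-7-methoxy-2,3-dihydro-1-benzofuran-5-carbaldehyde | O=Cc3cc(OC)c4c(c3)[C@H](CO)[C@H](c5ccc(OCc6ccccc6)c(OC)c5)O4 | intermediate
10 | (2R,3R)-2-[4-(benzyloxy)-3-methoxyphenyl]-3-{[(tert-butyldimethylsilyl)oxy]methyl}-7-methoxy-2,3-dihydro-1-benzofuran-5-carbaldehyde | O=Cc3cc(OC)c4c(c3)[C@H](CO[Si](C)(C)C(C)(C)C)[C@H](c5ccc(OCc6ccccc6)c(OC)c5)O4 | intermediate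
11 | (tert-butyldimethylsilyloxy)acetaldehyde | CC(C)(C)[Si](C)(C)OCC=O | starting material
12 | methyl acrylate | C=CC(=O)OC | starting material
13 | methyl 4-[(tert-butyldimethylsilyl)oxy]-3-hydroxy-2-methylidenebutanoate (racemic) | C=C(C(=O)OC)C(O)CO[Si](C)(C)C(C)(C)C | intermediate
14 | methyl 3-acetoxy-4-[(tert-butyldimethylsilyl)oxy]-2-methylidenebutanoate (racemic) | C=C(C(=O)OC)C(OC(C)=O)CO[Si](C)(C)C(C)(C)C | intermediate
15 | methyl (2E)-4-[(tert-butyldimethylsilyl)oxy]-2-[(4,4,5,5-tetramethyl-1,3,2-dioxaborolan-2-yl)methyl]but-2-enoate | COC(=O)/C(CB1OC(C)(C)C(C)(C)O1)=C/CO[Si](C)(C)C(C)(C)C | intermediate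
16 | (2E)-4-[(tert-butyldimethylsilyl)oxy]-2-[(4,4,5,5-tetramethyl-1,3,2-dioxaborolan-2-yl)methyl]but-2-en-1-ol | OC/C(CB1OC(C)(C)C(C)(C)O1)=C/CO[Si](C)(C)C(C)(C)C | intermediate
17 | tert-butyl({(2E)-4-chloro-3-[(4,4,5,5-tetramethyl-1,3,2-dioxaborolan-2-yl)methyl]but-2-en-1-yl}oxy)dimethylsilane | ClC/C(CB1OC(C)(C)C(C)(C)O1)=C/CO[Si](C)(C)C(C)(C)C | intermediate
18 | pinacol borate of the syn adduct, 2-{[(1R,2R)-1-(benzofuran-5-yl unit of 10)-2-{[(tert-butyldimethylsilyl)oxy]methyl}-3-(chloromethyl)but-3-en-1-yl]oxy}-4,4,5,5-tetramethyl-1,3,2-dioxaborolane | ClCC(=C)[C@H](CO[Si](C)(C)C(C)(C)C)[C@@H](OB1OC(C)(C)C(C)(C)O1)c3cc(OC)c4c(c3)[C@H](CO[Si](C)(C)C(C)(C)C)[C@H](c5ccc(OCc6ccccc6)c(OC)c5)O4 | intermediate (not isolated)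
19 | (2R,3R)-2-[4-(benzyloxy)-3-methoxyphenyl]-3-{[(tert-butyldimethylsilyl)oxy]methyl}-5-[(2R,3R)-3-{[(tert-butyldimethylsilyl)oxy]methyl}-4-methylideneoxolan-2-yl]-7-methoxy-2,3-dihydro-1-benzofuran | C=C2CO[C@@H](c3cc(OC)c4c(c3)[C@H](CO[Si](C)(C)C(C)(C)C)[C@H](c5ccc(OCc6ccccc6)c(OC)c5)O4)[C@H]2CO[Si](C)(C)C(C)(C)C | intermediate
20 | (3R,6R,7R)-6-(benzofuran-5-yl unit of 10)-7-{[(tert-butyldimethylsilyl)oxy]methyl}-1,5-dioxaspiro[2.4]heptane, epoxide oxygen trans to aryl and CH2OTBS | C1[C@@]2(O1)CO[C@@H](c3cc(OC)c4c(c3)[C@H](CO[Si](C)(C)C(C)(C)C)[C@H](c5ccc(OCc6ccccc6)c(OC)c5)O4)[C@H]2CO[Si](C)(C)C(C)(C)C | intermediate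
21 | 1-(benzyloxy)-4-bromo-2-methoxybenzene | COc1cc(Br)ccc1OCc1ccccc1 | starting material
22 | [4-(benzyloxy)-3-methoxyphenyl]magnesium bromide | COc1cc([Mg]Br)ccc1OCc1ccccc1 | intermediate (not isolated)
23 | (3S,4R,5R)-3-{[4-(benzyloxy)-3-methoxyphenyl]methyl}-5-(benzofuran-5-yl unit of 10)-4-{[(tert-butyldimethylsilyl)oxy]methyl}oxolan-3-ol | COc1cc(C[C@@]2(O)CO[C@@H](c3cc(OC)c4c(c3)[C@H](CO[Si](C)(C)C(C)(C)C)[C@H](c5ccc(OCc6ccccc6)c(OC)c5)O4)[C@H]2CO[Si](C)(C)C(C)(C)C)ccc1OCc1ccccc1 | intermediate
24 | (3S,4R,5R)-3-{[4-(benzyloxy)-3-methoxyphenyl]methyl}-5-{(2R,3R)-2-[4-(benzyloxy)-3-methoxyphenyl]-3-(hydroxymethyl)-7-methoxy-2,3-dihydro-1-benzofuran-5-yl}-4-(hydroxymethyl)oxolan-3-ol | COc1cc(C[C@@]2(O)CO[C@@H](c3cc(OC)c4c(c3)[C@H](CO)[C@H](c5ccc(OCc6ccccc6)c(OC)c5)O4)[C@H]2CO)ccc1OCc1ccccc1 | intermediate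
25 | (3S,4R,5R)-3-[(4-hydroxy-3-methoxyphenyl)methyl]-5-[(2R,3R)-2-(4-hydroxy-3-methoxyphenyl)-3-(hydroxymethyl)-7-methoxy-2,3-dihydro-1-benzofuran-5-yl]-4-(hydroxymethyl)oxolan-3-ol | COc1cc(C[C@@]2(O)CO[C@@H](c3cc(OC)c4c(c3)[C@H](CO)[C@H](c3ccc(O)c(OC)c3)O4)[C@H]2CO)ccc1O | target

## Step count and risks

Total: 17 steps. Longest linear sequence: 12 steps (steps 1–7 and 13–17, from 1 to 25); the boronate branch (steps 8–12) has 5 steps.

**Step 13 (key step).** The doubly substituted boronate may add slowly, so that the uncatalysed pathway erodes the facial selectivity, and silyl migration may compete with ring closure once the alkoxide is free. The fallback replaces catalyst control by reagent control. From 17, exchange of pinacol for diethanolamine gives the dioxazaborocane F1. With diisopropyl (2S,3S)-tartrate in ether/brine, F1 gives the tartrate allylboronate F2. F2 adds to 10 in toluene over 4 Å MS at −78 °C through the same chair, the tartrate now choosing the aldehyde face, and hydrolytic work-up gives the free syn homoallylic alcohol F3. F3 is closed with KOt-Bu in THF at low temperature, and the route is rejoined at 19.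

**Step 5.** Enantioselectivity may erode because the methoxy group next to the ether oxygen changes how the benzyloxy arm sits in the catalyst pocket; a trans by-product would be a separable diastereomer, the enantiomer is not. The fallback is resolution in place of induction. From 7, reduction with a tartrate work-up gives 8 as an isolated alcohol. Esterification with (S)-O-methylmandelic acid (DCC, DMAP) gives the (S)-O-methylmandelate F4, together with the mandelate F5 of the minor enantiomer. These are diastereomers and are separated by chromatography or crystallisation. Methanolysis of F4 (K2CO3, MeOH) returns 8, and acid hydrolysis of its acetal rejoins the route at 9.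

**Step 12.** The boronate may be lost during chlorination, by protodeboronation through traces of HCl or by attack of the chlorophosphonium reagent on the nucleophilic allylboron unit, or the allylic system may transpose. The fallback uses a leaving group installed by acylation and ionised by palladium. From 16, methyl chloroformate and pyridine give the allylic methyl carbonate F6. F6 undergoes the same (R)-TRIP-catalysed allylboration with 10 to give the borate carbonate F7. Pd(PPh3)4 in THF then ionises the carbonate; the methoxide set free takes boron off the oxygen, and the alkoxide closes onto the 2-substituted π-allyl unit, either terminus giving the same ring. The route is rejoined at 19.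

**Step 15.** The magnesium halide may rearrange the spiro-epoxide to an aldehyde before the organocopper species attacks, after which the Grignard reagent would add to that aldehyde, or it may open the epoxide to a halohydrin. The fallback is a reductive cross-electrophile coupling without an organomagnesium reagent. From 20 and bromide 21 directly, NiBr2(dme) and 2,2'-bipyridine with NaI, Et3N·HCl and Mn powder in DMPU are used. Iodide opens the epoxide at CH2 to the iodohydrin F8 in the flask, whose primary radical is coupled with the arylnickel species. The route is rejoined at 23.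

## Further compounds

F1 | step 13 | 2-{(2E)-4-[(tert-butyldimethylsilyl)oxy]-2-(chloromethyl)but-2-en-1-yl}-1,3,6,2-dioxazaborocane | ClC/C(CB1OCCNCCO1)=C/CO[Si](C)(C)C(C)(C)C
F2 | step 13 | diisopropyl (4S,5S)-2-{(2E)-4-[(tert-butyldimethylsilyl)oxy]-2-(chloromethyl)but-2-en-1-yl}-1,3,2-dioxaborolane-4,5-dicarboxylate | CC(C)OC(=O)[C@H]1OB(C/C(CCl)=C\CO[Si](C)(C)C(C)(C)C)O[C@@H]1C(=O)OC(C)C
F3 | step 13 | (1R,2R)-1-(benzofuran-5-yl unit of 10)-2-{[(tert-butyldimethylsilyl)oxy]methyl}-3-(chloromethyl)but-3-en-1-ol | ClCC(=C)[C@H](CO[Si](C)(C)C(C)(C)C)[C@@H](O)c3cc(OC)c4c(c3)[C@H](CO[Si](C)(C)C(C)(C)C)[C@H](c5ccc(OCc6ccccc6)c(OC)c5)O4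
F4 | step 5 | (S)-2-methoxy-2-phenylacetate of 8 | COC(OC)c3cc(OC)c4c(c3)[C@H](COC(=O)[C@@H](OC)c7ccccc7)[C@H](c5ccc(OCc6ccccc6)c(OC)c5)O4
F5 | step 5 | (S)-2-methoxy-2-phenylacetate of the enantiomer of 8 | COC(OC)c3cc(OC)c4c(c3)[C@@H](COC(=O)[C@@H](OC)c7ccccc7)[C@@H](c5ccc(OCc6ccccc6)c(OC)c5)O4
F6 | step 12 | (2E)-4-[(tert-butyldimethylsilyl)oxy]-2-[(4,4,5,5-tetramethyl-1,3,2-dioxaborolan-2-yl)methyl]but-2-en-1-yl methyl carbonate | COC(=O)OC/C(CB1OC(C)(C)C(C)(C)O1)=C/CO[Si](C)(C)C(C)(C)C
F7 | step 12 | pinacol borate of the syn adduct carrying the allylic methyl carbonate | COC(=O)OCC(=C)[C@H](CO[Si](C)(C)C(C)(C)C)[C@@H](OB1OC(C)(C)C(C)(C)O1)c3cc(OC)c4c(c3)[C@H](CO[Si](C)(C)C(C)(C)C)[C@H](c5ccc(OCc6ccccc6)c(OC)c5)O4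
F8 | step 15 | (3S,4R,5R)-5-(benzofuran-5-yl unit of 10)-4-{[(tert-butyldimethylsilyl)oxy]methyl}-3-(iodomethyl)oxolan-3-ol | IC[C@@]2(O)CO[C@@H](c3cc(OC)c4c(c3)[C@H](CO[Si](C)(C)C(C)(C)C)[C@H](c5ccc(OCc6ccccc6)c(OC)c5)O4)[C@H]2CO[Si](C)(C)C(C)(C)C
A1 | alternative 1 | aryl diazoacetate on the fully silylated tetrahydrofuran core | COc1cc(C[C@@]2(O[Si](CC)(CC)CC)CO[C@@H](c3cc(OC)c(OCc4ccc(O[Si](C)(C)C(C)(C)C)c(OC)c4)c(c3)C(=[N+]=[N-])C(=O)OC)[C@H]2CO[Si](C)(C)C(C)(C)C)ccc1O[Si](C)(C)C(C)(C)C
A2 | alternative 1 | silylated target skeleton with a cis C3 methyl ester on ring D | COc1cc(C[C@@]2(O[Si](CC)(CC)CC)CO[C@@H](c3cc(OC)c4c(c3)[C@H](C(=O)OC)[C@H](c3ccc(O[Si](C)(C)C(C)(C)C)c(OC)c3)O4)[C@H]2CO[Si](C)(C)C(C)(C)C)ccc1O[Si](C)(C)C(C)(C)C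
A3 | alternative 2 | threo 2-bromo-4-(dimethoxymethyl)-6-methoxyphenyl ether of 1-[4-(benzyloxy)-3-methoxyphenyl]-2,3-epoxypropan-1-ol | COC(OC)c1cc(OC)c(O[C@@H](c2ccc(OCc3ccccc3)c(OC)c2)[C@@H]4CO4)c(Br)c1
A4 | alternative 2 | cis-2-aryl-3-(hydroxymethyl)-7-methoxy-2,3-dihydrobenzofuran-5-carbaldehyde dimethyl acetal (identical with 8) | COC(OC)c3cc(OC)c4c(c3)[C@H](CO)[C@H](c3ccc(OCc5ccccc5)c(OC)c3)O4
A5 | alternative 3 | 4-[(1R,2R)-2-(2-bromo-3-methoxyphenyl)-3-[(tert-butyldimethylsilyl)oxy]-1-hydroxypropyl]-2-methoxyphenyl 4-methylbenzenesulfonate | COc1cccc([C@H](CO[Si](C)(C)C(C)(C)C)[C@@H](O)c2ccc(OS(=O)(=O)c3ccc(C)cc3)c(OC)c2)c1Br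
A6 | alternative 3 | (2R,3R)-cis-2-(3-methoxy-4-tosyloxyphenyl)-3-{[(tert-butyldimethylsilyl)oxy]methyl}-7-methoxy-2,3-dihydrobenzofuran | c3cc(OC)c4c(c3)[C@H](CO[Si](C)(C)C(C)(C)C)[C@H](c5ccc(OS(=O)(=O)c6ccc(C)cc6)c(OC)c5)O4
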